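## Structural features

The target is a cis-fused bicyclo[4.4.0]decene (labdane locants throughout). Ring A (C1–C5, C10) is a cyclohexane with the gem-dimethyl carbon C4 and a secondary carbinol at C2. Ring B (C5–C10) is a cyclohexene whose tetrasubstituted alkene C8=C9 carries the hydroxymethyl C17 on C8 and, on C9, the chain C11–C12 that ends at the β-carbon C13 of a furan-2(5H)-one. The rings share the C5–C10 bond; C10 is quaternary (methyl C20), C5 is a methine, and H5 and C20 lie on the same face. There are four stereocentres (2S,5R,6S,10S): C10, C5 and C6 are contiguous, C2 is isolated but 1,3 to both C4 and C10, and both secondary hydroxyls lie on the face opposite to C20. Fragile elements are the butenolide (base, hydride, nucleophiles), the primary allylic alcohol at C17 (ionisation in strong acid), and any intermediate in which a free 6-hydroxyl faces a C17 ester or a C9 ketone (five-membered lactone or hemiketal). The real difficulty is the quaternary C10, cis to H5 and bonded directly to the fully substituted alkene carbon C9, together with an alkene whose four substituents must be placed without ambiguity. The key step exploits that C10 is β to the C2 oxygen and bonded to sp2 C9: with C2 as a ketone, C1=C10 is an enone, C9–C10 is the bond an alkenylpalladium makes by conjugate carbometalation, and the three-atom bridge C6–C7–C8 from C5 forces the cis fusion.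

## Logic of the disconnections

**C12–C13.** 28 is first taken back to its tris-silyl ether 27, and 27 is cut between C12 and C13 into 24 and 25. The butenolide is the most fragile part, so it should arrive last and intact. The gain is that no earlier step has to tolerate it. The demand is an sp3–sp2 coupling from a primary iodide that spares silyl ethers and the lactone, which points to an alkylzinc (26).

**C12–I, O–PMB and O–Si bonds.** 24 goes back through 23 and 22 to 21. Only the C12 oxygen carries a PMB group, so it can be freed and turned into the iodide while O2, O6 and O17 stay silylated. The demand is an oxidative PMB cleavage that leaves an allylic silyl ether alone.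

**C2–H and C17–H.** 21 goes back through 20 to 19. Returning C2 to a ketone and C17 to an ester restores the two groups that make the ring closure possible. The demand is hydride delivery to C2 from the face of C20 and H5.

**C9–C10 (ring B).** 19 is cut to 18. This removes ring B, the quaternary centre and one stereocentre at once and leaves a monocyclic enone with an open chain. The demand is an alkenyl electrophile at C9 with the leaving group cis to C7, and a closure in which capture by hydride comes after, not before, the C–C bond formation.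

**C9–O (triflate).** 18 goes back to 17. The β-keto ester places the oxygen on C9 and the ester on C8 without any regiochemical question. The demand is O-sulfonylation through the non-chelated enolate so that the triflate ends trans to the ester.

**C7–C8.** 17 is cut into 9 (activated as 16) and 15. The cut lies next to the nucleophilic carbon of a 1,3-dicarbonyl and separates the achiral side-chain carbons from the ring fragment that holds both stereocentres. C6 is carried as a silyl ether from the start. A feed with C6 as a ketone was avoided, because C5 would then be a vinylogous 1,3-dicarbonyl position, C6/C9 a 1,4-diketone, and a free 6-hydroxyl would close onto C9 or C17. The demand is an SN2 reaction at a β-branched, β-oxygenated primary carbon, hence the triflate, with C- rather than O-alkylation.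

**C8–C9 and O–C12 of the side chain.** 15 is cut into 12 and 13, and 12 into 10 and 11. Both bonds are made by additions to cheap acceptors (nitrile, acrylonitrile). The demand is only that the PMB ether survives a brief acidic hydrolysis.

**C7–C(auxiliary).** 9 goes back through 8 to 7. The extra carbon is the stereocentre that controlled C6; once it has done so it is excised as a diol equivalent. The demand is a glycol cleavage that leaves the enone and the silyl ether alone.

**C10–C20 and enone transposition.** 7 goes back through 6 to 5. Ring A is masked as a vinylogous ester, which has a single enolisable position (C5) and becomes the enone with the methyl in place after 1,2-addition. The demand is addition to a hindered carbonyl without enolisation towards the β-silyloxy group.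

**C5–C6.** 5 goes back to 4, and 4 is cut into 2 and 3. This one bond sets C5 and C6 together; the absolute configuration is taken from the chiral pool. The demand is the anti relation at C5/C6 (ring-locked enolate) and non-chelation attack on the α-alkoxy aldehyde.

**C2–O (enol ether).** 2 goes back to 1 by O-ethylation of the symmetrical dione.

## Other disconnections considered

**Alternative 1:** The cut is C7–C8 inside ring B. The substrate A2 is a ring A cyclohexane that already holds the quaternary C10 with a β-keto ester arm (C9, C8, C17) and, cis to it on C5, the silyl enol ether of an acetyl group (C6, C7). Oxidation at an anode or with (NH4)2Ce(NO3)6 would turn one of the two electron-rich π systems into a radical (cation) that the other traps; C7–C8 forms in a six-membered closure and loss of silicon gives the 1,4-diketone A1.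
- In its favour: two nucleophilic carbons are joined without prior activation. The later C8=C9 alkene would come from a ring enol triflate whose geometry is fixed by the ring, which is better than the open-chain geometry problem of the chosen plan (step 9). The C11–C12 chain could be attached late by an sp2–sp3 coupling, which is the equal of the chosen plan in convergence.
- Against it: the closure does not create C10. A2 must already carry the quaternary centre, its cis relation to C5 and the C2 carbinol, so the hardest element is moved to an unsolved earlier stage. A1 has C5 α to the C6 ketone, so the cis fusion is open to epimerisation, and C6 must still be reduced from a defined face next to the C9 ketone.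
- Comparison: a radical-cation coupling beside a second enolisable ketone is less predictable than palladium insertion into one C–O bond. The step count should be no shorter, because redox adjustments at C6 and C9 and the synthesis of A2 replace a short chiral-pool feed.

**Alternative 2:** The cut removes C5–C10 and C6–C7 together. The open-chain substrate A4 carries a 2-methoxycarbonyl diene C7=C8–C9=C10 and, four atoms away, a Z silyl enol ether C5=C6. Heat or Me2AlCl would bring about an inverse-demand intramolecular Diels–Alder reaction to A3, closing both rings.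
- In its favour, and better than the chosen plan: both rings, three stereocentres (C5, C6, C10) and the C8=C9 alkene arise in one step. The Z enol ether translates suprafacially into the required C5/C6 relation. A3 already has both oxygens at their final oxidation level, so the endgame would be about two steps shorter.
- Against it: C10 is a fully substituted diene terminus, so one substituent must sit inside the s-cis diene, and the dienophile carbon C5 is flanked by the quaternary C4. Facial and endo/exo selectivity would have to be relayed from the single C2 stereocentre in the tether. Both alkene geometries of A4 (drawn with the tether inside the diene) must be made pure. A Lewis acid opens a stepwise Mukaiyama–Michael path that loses stereospecificity.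
- Comparison: on step economy of ring construction the alternative is the better. On certainty of the ring fusion and ease of making the substrate the chosen plan is safer, since its cis fusion is a geometric necessity and not a selectivity.

**Alternative 3:** The cut is C3–C4 in ring A. The substrate A6 is a ring B cyclohexenone (C6 ketone) with an isopropylidene group on C5, the quaternary C10 bearing an acetonyl arm (C1–C3), and the finished C8=C9 enoate. KOtBu or pyrrolidine would generate the C3 enolate or enamine, which adds to C4 in a 6-endo-trig Michael closure and gives the 2,6-dione A5 after protonation at C5.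
- In its favour: the gem-dimethyl quaternary C4 is made in the closure from an acetone-derived unit with no precious metal, which is the equal of the chosen plan (where C4 is bought ready-made). If the cis fusion is the more stable one, C5 would correct itself by equilibration, which would be better than kinetic control.
- Against it: as in alternative 1, an enantiopure quaternary C10 must exist before the key step. Conjugate addition that creates a quaternary carbon on a β,β-disubstituted enone is slow and reversible. The C7 methylene lies between the C6 ketone and the enoate, so base can move the alkene into conjugation with the ketone. The preference for cis over trans at C5 is not assured. A5 then needs two ketones reduced with different facial demands and told apart.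
- Comparison: the mechanism is simple and cheap, but the plan leaves C10 unsolved and adds redox and isomerisation risk; the step count should be similar or longer.

Key step: step 10

Remarks before the steps:
- 18 and 19 were checked atom by atom against the target. Both carry the (5R,6S) array, 18 has the triflate cis to C7 (E), and 19 is cis-fused (10S); neither structure needed correction. The feed to 18 was redesigned.
- Assumption: 3 is taken as the commercial L-series aldehyde and is distilled before use.
- The descriptor at C6 reads R in 4–9 and 16 and S from 17 on, and that at C5 reads S in 4–6 and R from 7 on. These changes come only from priority changes; no bond at either centre is broken.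

## Route

Step 1
Reactants: 1 5,5-dimethylcyclohexane-1,3-dione (dimedone)
Product: 2 3-ethoxy-5,5-dimethylcyclohex-2-en-1-one
Conditions: EtOH, TsOH (cat.), toluene, reflux (Dean–Stark)
Reagents that add atoms: ethanol, CCO
Why: Acid-catalysed enol etherification of a cyclic 1,3-dione; it gives a vinylogous ester with a single kinetic enolisation site, the carbon that becomes C5.

Step 2
Reactants: 2 3-ethoxy-5,5-dimethylcyclohex-2-en-1-one; 3 (S)-2,2-dimethyl-1,3-dioxolane-4-carbaldehyde
Product: 4 (6S)-6-{(R)-[(4S)-2,2-dimethyl-1,3-dioxolan-4-yl](hydroxy)methyl}-3-ethoxy-5,5-dimethylcyclohex-2-en-1-one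
Conditions: LiN(i-Pr)2, THF, −78 °C; 3, −78 °C; AcOH quench at −78 °C
Reagents that add atoms: none
Why: Aldol addition of the kinetic α'-lithium enolate of a vinylogous ester (Stork–Danheiser enolate). The ring-locked E(O)-enolate reacts through a Zimmerman–Traxler-type chair and should give the anti C5/C6 relation; Felkin–Anh (non-chelation) attack on the α-alkoxy aldehyde should give the anti C6/C7 relation. The S configuration of 3 therefore fixes C6 and, through it, C5.

Step 3
Reactants: 4 (6S)-6-{(R)-[(4S)-2,2-dimethyl-1,3-dioxolan-4-yl](hydroxy)methyl}-3-ethoxy-5,5-dimethylcyclohex-2-en-1-one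
Product: 5 (6S)-6-{(R)-[(tert-butyldimethylsilyl)oxy][(4S)-2,2-dimethyl-1,3-dioxolan-4-yl]methyl}-3-ethoxy-5,5-dimethylcyclohex-2-en-1-one
Conditions: TBSOTf, 2,6-lutidine, CH2Cl2, −78 → 0 °C
Reagents that add atoms: tert-butyldimethylsilyl trifluoromethanesulfonate, CC(C)(C)[Si](C)(C)OS(=O)(=O)C(F)(F)F
Why: Silylation of a hindered secondary alcohol with a silyl triflate; it blocks retro-aldol cleavage and the later closures of O6 onto C9 or C17, and touches no stereocentre.

Step 4
Reactants: 5 (6S)-6-{(R)-[(tert-butyldimethylsilyl)oxy][(4S)-2,2-dimethyl-1,3-dioxolan-4-yl]methyl}-3-ethoxy-5,5-dimethylcyclohex-2-en-1-one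
Product: 7 (4R)-4-{(R)-[(tert-butyldimethylsilyl)oxy][(4S)-2,2-dimethyl-1,3-dioxolan-4-yl]methyl}-3,5,5-trimethylcyclohex-2-en-1-one, via tertiary carbinol 6 (not isolated)
Conditions: MeLi, CeCl3, THF, −78 °C; then 1 M aq. HCl, THF, 0 °C
Reagents that add atoms: methyllithium, [Li]C; water, O
Why: Stork–Danheiser enone transposition. The weakly basic organocerium adds 1,2 to the hindered carbonyl without enolising towards the β-silyloxy group; cold dilute acid then ionises the tertiary carbinol and hydrolyses the enol ether, giving the C2 ketone and C1=C10. C5–H is not involved, and the carbinol stereocentre of 6 is destroyed.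

Step 5
Reactants: 7 (4R)-4-{(R)-[(tert-butyldimethylsilyl)oxy][(4S)-2,2-dimethyl-1,3-dioxolan-4-yl]methyl}-3,5,5-trimethylcyclohex-2-en-1-one
Product: 9 (4R)-4-{(1R)-1-[(tert-butyldimethylsilyl)oxy]-2-hydroxyethyl}-3,5,5-trimethylcyclohex-2-en-1-one, via α-silyloxy aldehyde 8 (not isolated)
Conditions: H5IO6, EtOAc, rt; filtrate through NaHCO3, then NaBH4, MeOH, −40 °C
Reagents that add atoms: none
Why: Periodic acid hydrolyses the terminal acetonide and cleaves the resulting glycol in one operation, excising the auxiliary carbon. Borohydride then reduces the aldehyde far faster than the hindered β,β-disubstituted enone. Any diol already formed in step 4 converges on the same aldehyde.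

Step 6
Reactants: 10 (4-methoxyphenyl)methanol; 11 acrylonitrile
Product: 12 3-[(4-methoxyphenyl)methoxy]propanenitrile
Conditions: NaH (5 mol %), THF, 0 °C → rt
Reagents that add atoms: none
Why: Base-catalysed oxa-Michael addition (cyanoethylation) of a primary alcohol; it installs O–C12 and the carbons C12, C11 and C9.

Step 7
Reactants: 12 3-[(4-methoxyphenyl)methoxy]propanenitrile; 13 methyl bromoacetate
Product: 15 methyl 5-[(4-methoxyphenyl)methoxy]-3-oxopentanoate, via bromozinc enaminate 14 (not isolated)
Conditions: Zn (activated), THF, reflux, slow addition of 13; then 1 M aq. HCl, rt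
Reagents that add atoms: water, O
Why: Blaise reaction: the zinc ester enolate adds to the nitrile and the zinc enaminate is hydrolysed to the β-keto ester; the PMB ether tolerates the brief dilute acid.

Step 8
Reactants: 9 (4R)-4-{(1R)-1-[(tert-butyldimethylsilyl)oxy]-2-hydroxyethyl}-3,5,5-trimethylcyclohex-2-en-1-one; 15 methyl 5-[(4-methoxyphenyl)methoxy]-3-oxopentanoate
Product: 17 methyl 2-{(2S)-2-[(tert-butyldimethylsilyl)oxy]-2-[(1R)-2,6,6-trimethyl-4-oxocyclohex-2-en-1-yl]ethyl}-5-[(4-methoxyphenyl)methoxy]-3-oxopentanoate (epimers at C8), via primary triflate 16 (not isolated)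
Conditions: 9, Tf2O, 2,6-lutidine, CH2Cl2, −78 °C; then into 15/NaH (3 equiv), THF, −78 → 0 °C
Reagents that add atoms: none
Why: SN2 C-alkylation of a β-keto ester sodium enolate. The triflate is chosen because C7 is β-branched and β-oxygenated, and the tight sodium enolate in THF should favour carbon over oxygen attack. The mild enolate leaves the ring enone and C5 alone, and the C8 stereocentre is lost in the next step.

Step 9
Reactants: 17 methyl 2-{(2S)-2-[(tert-butyldimethylsilyl)oxy]-2-[(1R)-2,6,6-trimethyl-4-oxocyclohex-2-en-1-yl]ethyl}-5-[(4-methoxyphenyl)methoxy]-3-oxopentanoate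
Product: 18 methyl (2E)-2-{(2S)-2-[(tert-butyldimethylsilyl)oxy]-2-[(1R)-2,6,6-trimethyl-4-oxocyclohex-2-en-1-yl]ethyl}-5-[(4-methoxyphenyl)methoxy]-3-[(trifluoromethanesulfonyl)oxy]pent-2-enoate
Conditions: Tf2O, 25% aq. Me4NOH, toluene, 0–5 °C
Reagents that add atoms: trifluoromethanesulfonic anhydride, O=S(=O)(OS(=O)(=O)C(F)(F)F)C(F)(F)F
Why: Biphasic O-triflation of a β-keto ester enolate. With the non-coordinating tetramethylammonium ion the enolate is not chelated and should adopt the dipole-minimised geometry with the oxygen anti to the ester, which gives the E enol triflate (triflate cis to C7). Hydroxide deprotonates only the 1,3-dicarbonyl, so the ring enone is not enolised.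

Step 10
Reactants: 18 methyl (2E)-2-{(2S)-2-[(tert-butyldimethylsilyl)oxy]-2-[(1R)-2,6,6-trimethyl-4-oxocyclohex-2-en-1-yl]ethyl}-5-[(4-methoxyphenyl)methoxy]-3-[(trifluoromethanesulfonyl)oxy]pent-2-enoate
Product: 19 methyl (4S,4aR,8aS)-4-[(tert-butyldimethylsilyl)oxy]-1-{2-[(4-methoxyphenyl)methoxy]ethyl}-5,5,8a-trimethyl-7-oxo-3,4,4a,5,6,7,8,8a-octahydronaphthalene-2-carboxylate
Conditions: Pd(OAc)2 (10 mol %), PPh3 (20 mol %), HCO2Na (3 equiv), Et4NCl, DMF, 70 °C
Reagents that add atoms: none
Why: Zerovalent palladium, formed from Pd(OAc)2 and PPh3, inserts into the C9–O bond of the electron-poor enol triflate, and the alkenylpalladium adds syn across C1=C10 with C9 bonding to C10, a 6-exo-trig carbopalladation that closes ring B. The palladium left at C1 is α to the C2 carbonyl and has no β-hydrogen within reach because C10 is now quaternary, so it exchanges triflate for formate, loses CO2 and reductively eliminates C1–H. The closest known reaction type is the formate-mediated reductive Heck (conjugate) addition of alkenyl triflates to β,β-disubstituted enones, here in intramolecular form. The only new stereocentre, C10, is controlled by C5: the three-atom tether C6–C7–C8 can deliver C9 only to the face of ring A on which C6 stands, so the fusion is cis (10S from 5R). Exo closure at C10 is favoured over 7-endo attack at C1 by ring size and by the polarisation of the enone. The step needs the triflate cis to C7, which 18 has by construction, and needs cyclisation to outrun formate capture of the alkenylpalladium, which the intramolecular setting and the sparingly soluble formate favour. The C6 stereocentre, silyl ether, PMB ether and ester are not touched.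

Step 11
Reactants: 19 methyl (4S,4aR,8aS)-4-[(tert-butyldimethylsilyl)oxy]-1-{2-[(4-methoxyphenyl)methoxy]ethyl}-5,5,8a-trimethyl-7-oxo-3,4,4a,5,6,7,8,8a-octahydronaphthalene-2-carboxylate
Product: 21 {(4S,4aR,7S,8aS)-4-[(tert-butyldimethylsilyl)oxy]-7-hydroxy-1-{2-[(4-methoxyphenyl)methoxy]ethyl}-5,5,8a-trimethyl-3,4,4a,5,6,7,8,8a-octahydronaphthalen-2-yl}methanol, via hydroxy ester 20 (not isolated)
Conditions: LiBH(s-Bu)3, THF, −78 °C; then i-Bu2AlH (4 equiv), −78 → 0 °C; aq. potassium sodium tartrate
Reagents that add atoms: none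
Why: Diastereoselective ketone reduction followed by ester reduction in one flask. The bulky borohydride should attack C2 from the convex face of the cis-fused bicycle (the face of C20 and H5, equatorial trajectory in the chair that keeps the 6-silyloxy group equatorial on ring B), because the other face is screened by ring B and the axial 4α-methyl; this sets 2S. The tetrasubstituted enoate is inert to this reagent at −78 °C and is then reduced 1,2 by i-Bu2AlH to the allylic alcohol.

Step 12
Reactants: 21 {(4S,4aR,7S,8aS)-4-[(tert-butyldimethylsilyl)oxy]-7-hydroxy-1-{2-[(4-methoxyphenyl)methoxy]ethyl}-5,5,8a-trimethyl-3,4,4a,5,6,7,8,8a-octahydronaphthalen-2-yl}methanol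
Product: 22 (4S,4aR,7S,8aS)-4,7-bis[(tert-butyldimethylsilyl)oxy]-2-{[(tert-butyldimethylsilyl)oxy]methyl}-1-{2-[(4-methoxyphenyl)methoxy]ethyl}-5,5,8a-trimethyl-3,4,4a,5,6,7,8,8a-octahydronaphthalene
Conditions: TBSOTf (3 equiv), 2,6-lutidine, CH2Cl2, −78 → 0 °C
Reagents that add atoms: tert-butyldimethylsilyl trifluoromethanesulfonate, CC(C)(C)[Si](C)(C)OS(=O)(=O)C(F)(F)F
Why: Silylation of the primary allylic and the secondary alcohol; it leaves the C12 oxygen as the only one that can be unmasked oxidatively.

Step 13
Reactants: 22 (4S,4aR,7S,8aS)-4,7-bis[(tert-butyldimethylsilyl)oxy]-2-{[(tert-butyldimethylsilyl)oxy]methyl}-1-{2-[(4-methoxyphenyl)methoxy]ethyl}-5,5,8a-trimethyl-3,4,4a,5,6,7,8,8a-octahydronaphthalene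
Product: 23 2-[(4S,4aR,7S,8aS)-4,7-bis[(tert-butyldimethylsilyl)oxy]-2-{[(tert-butyldimethylsilyl)oxy]methyl}-5,5,8a-trimethyl-3,4,4a,5,6,7,8,8a-octahydronaphthalen-1-yl]ethan-1-ol
Conditions: DDQ, CH2Cl2/pH 7 buffer, 0 °C
Reagents that add atoms: none
Why: Oxidative cleavage of the electron-rich PMB ether by DDQ (benzylic hydride abstraction, then hydrolysis of the oxocarbenium ion); silyl ethers and the tetrasubstituted alkene are inert under buffered conditions.

Step 14
Reactants: 23 2-[(4S,4aR,7S,8aS)-4,7-bis[(tert-butyldimethylsilyl)oxy]-2-{[(tert-butyldimethylsilyl)oxy]methyl}-5,5,8a-trimethyl-3,4,4a,5,6,7,8,8a-octahydronaphthalen-1-yl]ethan-1-ol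
Product: 24 (4S,4aR,7S,8aS)-4,7-bis[(tert-butyldimethylsilyl)oxy]-2-{[(tert-butyldimethylsilyl)oxy]methyl}-1-(2-iodoethyl)-5,5,8a-trimethyl-3,4,4a,5,6,7,8,8a-octahydronaphthalene
Conditions: I2, PPh3, imidazole, CH2Cl2, 0 °C → rt
Reagents that add atoms: iodine, II
Why: Appel-type iodination of a primary alcohol through the alkoxyphosphonium ion (SN2 by iodide); neutral conditions spare the silyl ethers.

Step 15
Reactants: 24 (4S,4aR,7S,8aS)-4,7-bis[(tert-butyldimethylsilyl)oxy]-2-{[(tert-butyldimethylsilyl)oxy]methyl}-1-(2-iodoethyl)-5,5,8a-trimethyl-3,4,4a,5,6,7,8,8a-octahydronaphthalene; 25 4-bromofuran-2(5H)-one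
Product: 27 4-{2-[(4S,4aR,7S,8aS)-4,7-bis[(tert-butyldimethylsilyl)oxy]-2-{[(tert-butyldimethylsilyl)oxy]methyl}-5,5,8a-trimethyl-3,4,4a,5,6,7,8,8a-octahydronaphthalen-1-yl]ethyl}furan-2(5H)-one, via alkylzinc iodide 26 (not isolated)
Conditions: Zn (activated with BrCH2CH2Br, Me3SiCl), DMF, 40 °C; then 25, Pd2(dba)3 (2.5 mol %), SPhos (10 mol %), rt → 40 °C
Reagents that add atoms: none
Why: Negishi coupling: zinc inserts into the primary C–I bond, and the alkylzinc transmetalates to the alkenylpalladium formed by fast oxidative addition to the β-bromo butenolide; reductive elimination forms C12–C13. The organozinc is neither basic nor nucleophilic enough to attack the lactone or the silyl ethers, and no stereocentre is involved.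

Step 16
Reactants: 27 4-{2-[(4S,4aR,7S,8aS)-4,7-bis[(tert-butyldimethylsilyl)oxy]-2-{[(tert-butyldimethylsilyl)oxy]methyl}-5,5,8a-trimethyl-3,4,4a,5,6,7,8,8a-octahydronaphthalen-1-yl]ethyl}furan-2(5H)-one
Product: 28 4-{2-[(4S,4aR,7S,8aS)-4,7-dihydroxy-2-(hydroxymethyl)-5,5,8a-trimethyl-3,4,4a,5,6,7,8,8a-octahydronaphthalen-1-yl]ethyl}furan-2(5H)-one
Conditions: 48% aq. HF, MeCN, 0 °C → rt
Reagents that add atoms: none
Why: Global desilylation by acidic fluoride; the butenolide, which would not survive basic fluoride or alkoxide, is stable under these conditions, and no stereocentre is touched.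

## Compound list

1 | 5,5-dimethylcyclohexane-1,3-dione (dimedone) | CC1(C)CC(=O)CC(=O)C1 | starting material
2 | 3-ethoxy-5,5-dimethylcyclohex-2-en-1-one | CCOC1=CC(=O)CC(C)(C)C1 | intermediate
3 | (S)-2,2-dimethyl-1,3-dioxolane-4-carbaldehyde | O=C[C@@H]1COC(C)(C)O1 | starting material
4 | (6S)-6-{(R)-[(4S)-2,2-dimethyl-1,3-dioxolan-4-yl](hydroxy)methyl}-3-ethoxy-5,5-dimethylcyclohex-2-en-1-one | O=C1C=C(OCC)CC(C)(C)[C@H]1[C@@H](O)[C@@H]2COC(C)(C)O2 | intermediate
5 | (6S)-6-{(R)-[(tert-butyldimethylsilyl)oxy][(4S)-2,2-dimethyl-1,3-dioxolan-4-yl]methyl}-3-ethoxy-5,5-dimethylcyclohex-2-en-1-one | O=C1C=C(OCC)CC(C)(C)[C@H]1[C@@H](O[Si](C)(C)C(C)(C)C)[C@@H]2COC(C)(C)O2 | intermediate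
6 | (6S)-6-{(R)-[(tert-butyldimethylsilyl)oxy][(4S)-2,2-dimethyl-1,3-dioxolan-4-yl]methyl}-3-ethoxy-1,5,5-trimethylcyclohex-2-en-1-ol (either configuration at C1) | CC1(O)C=C(OCC)CC(C)(C)[C@H]1[C@@H](O[Si](C)(C)C(C)(C)C)[C@@H]2COC(C)(C)O2 | intermediate
7 | (4R)-4-{(R)-[(tert-butyldimethylsilyl)oxy][(4S)-2,2-dimethyl-1,3-dioxolan-4-yl]methyl}-3,5,5-trimethylcyclohex-2-en-1-one | CC1=CC(=O)CC(C)(C)[C@H]1[C@@H](O[Si](C)(C)C(C)(C)C)[C@@H]2COC(C)(C)O2 | intermediate
8 | (2R)-2-[(tert-butyldimethylsilyl)oxy]-2-[(1R)-2,6,6-trimethyl-4-oxocyclohex-2-en-1-yl]acetaldehyde | CC1=CC(=O)CC(C)(C)[C@H]1[C@@H](O[Si](C)(C)C(C)(C)C)C=O | intermediate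
9 | (4R)-4-{(1R)-1-[(tert-butyldimethylsilyl)oxy]-2-hydroxyethyl}-3,5,5-trimethylcyclohex-2-en-1-one | CC1=CC(=O)CC(C)(C)[C@H]1[C@@H](O[Si](C)(C)C(C)(C)C)CO | intermediate
10 | (4-methoxyphenyl)methanol | COc1ccc(CO)cc1 | starting material
11 | acrylonitrile | C=CC#N | starting material
12 | 3-[(4-methoxyphenyl)methoxy]propanenitrile | COc1ccc(COCCC#N)cc1 | intermediate
13 | methyl bromoacetate | COC(=O)CBr | starting material
14 | methyl (Z)-3-[(bromozincio)amino]-5-[(4-methoxyphenyl)methoxy]pent-2-enoate | COC(=O)/C=C(\N[Zn]Br)CCOCc1ccc(OC)cc1 | intermediate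
15 | methyl 5-[(4-methoxyphenyl)methoxy]-3-oxopentanoate | COC(=O)CC(=O)CCOCc1ccc(OC)cc1 | intermediate
16 | (2R)-2-[(tert-butyldimethylsilyl)oxy]-2-[(1R)-2,6,6-trimethyl-4-oxocyclohex-2-en-1-yl]ethyl trifluoromethanesulfonate | CC1=CC(=O)CC(C)(C)[C@H]1[C@@H](O[Si](C)(C)C(C)(C)C)COS(=O)(=O)C(F)(F)F | intermediate
17 | methyl 2-{(2S)-2-[(tert-butyldimethylsilyl)oxy]-2-[(1R)-2,6,6-trimethyl-4-oxocyclohex-2-en-1-yl]ethyl}-5-[(4-methoxyphenyl)methoxy]-3-oxopentanoate (epimers at C8) | CC1=CC(=O)CC(C)(C)[C@H]1[C@@H](O[Si](C)(C)C(C)(C)C)CC(C(=O)OC)C(=O)CCOCc1ccc(OC)cc1 | intermediate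
18 | methyl (2E)-2-{(2S)-2-[(tert-butyldimethylsilyl)oxy]-2-[(1R)-2,6,6-trimethyl-4-oxocyclohex-2-en-1-yl]ethyl}-5-[(4-methoxyphenyl)methoxy]-3-[(trifluoromethanesulfonyl)oxy]pent-2-enoate | CC1=CC(=O)CC(C)(C)[C@H]1[C@@H](O[Si](C)(C)C(C)(C)C)C/C(C(=O)OC)=C(\OS(=O)(=O)C(F)(F)F)CCOCc1ccc(OC)cc1 | intermediate
19 | methyl (4S,4aR,8aS)-4-[(tert-butyldimethylsilyl)oxy]-1-{2-[(4-methoxyphenyl)methoxy]ethyl}-5,5,8a-trimethyl-7-oxo-3,4,4a,5,6,7,8,8a-octahydronaphthalene-2-carboxylate | CC1(C)CC(=O)C[C@]2(C)C(CCOCc3ccc(OC)cc3)=C(C(=O)OC)C[C@H](O[Si](C)(C)C(C)(C)C)[C@H]12 | intermediate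
20 | methyl (4S,4aR,7S,8aS)-4-[(tert-butyldimethylsilyl)oxy]-7-hydroxy-1-{2-[(4-methoxyphenyl)methoxy]ethyl}-5,5,8a-trimethyl-3,4,4a,5,6,7,8,8a-octahydronaphthalene-2-carboxylate | CC1(C)C[C@H](O)C[C@]2(C)C(CCOCc3ccc(OC)cc3)=C(C(=O)OC)C[C@H](O[Si](C)(C)C(C)(C)C)[C@H]12 | intermediate
21 | {(4S,4aR,7S,8aS)-4-[(tert-butyldimethylsilyl)oxy]-7-hydroxy-1-{2-[(4-methoxyphenyl)methoxy]ethyl}-5,5,8a-trimethyl-3,4,4a,5,6,7,8,8a-octahydronaphthalen-2-yl}methanol | CC1(C)C[C@H](O)C[C@]2(C)C(CCOCc3ccc(OC)cc3)=C(CO)C[C@H](O[Si](C)(C)C(C)(C)C)[C@H]12 | intermediate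
22 | (4S,4aR,7S,8aS)-4,7-bis[(tert-butyldimethylsilyl)oxy]-2-{[(tert-butyldimethylsilyl)oxy]methyl}-1-{2-[(4-methoxyphenyl)methoxy]ethyl}-5,5,8a-trimethyl-3,4,4a,5,6,7,8,8a-octahydronaphthalene | CC1(C)C[C@H](O[Si](C)(C)C(C)(C)C)C[C@]2(C)C(CCOCc3ccc(OC)cc3)=C(CO[Si](C)(C)C(C)(C)C)C[C@H](O[Si](C)(C)C(C)(C)C)[C@H]12 | intermediate
23 | 2-[(4S,4aR,7S,8aS)-4,7-bis[(tert-butyldimethylsilyl)oxy]-2-{[(tert-butyldimethylsilyl)oxy]methyl}-5,5,8a-trimethyl-3,4,4a,5,6,7,8,8a-octahydronaphthalen-1-yl]ethan-1-ol | CC1(C)C[C@H](O[Si](C)(C)C(C)(C)C)C[C@]2(C)C(CCO)=C(CO[Si](C)(C)C(C)(C)C)C[C@H](O[Si](C)(C)C(C)(C)C)[C@H]12 | intermediate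
24 | (4S,4aR,7S,8aS)-4,7-bis[(tert-butyldimethylsilyl)oxy]-2-{[(tert-butyldimethylsilyl)oxy]methyl}-1-(2-iodoethyl)-5,5,8a-trimethyl-3,4,4a,5,6,7,8,8a-octahydronaphthalene | CC1(C)C[C@H](O[Si](C)(C)C(C)(C)C)C[C@]2(C)C(CCI)=C(CO[Si](C)(C)C(C)(C)C)C[C@H](O[Si](C)(C)C(C)(C)C)[C@H]12 | intermediate
25 | 4-bromofuran-2(5H)-one | O=C1C=C(Br)CO1 | starting material
26 | {2-[(4S,4aR,7S,8aS)-4,7-bis[(tert-butyldimethylsilyl)oxy]-2-{[(tert-butyldimethylsilyl)oxy]methyl}-5,5,8a-trimethyl-3,4,4a,5,6,7,8,8a-octahydronaphthalen-1-yl]ethyl}zinc iodide | CC1(C)C[C@H](O[Si](C)(C)C(C)(C)C)C[C@]2(C)C(CC[Zn]I)=C(CO[Si](C)(C)C(C)(C)C)C[C@H](O[Si](C)(C)C(C)(C)C)[C@H]12 | intermediate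
27 | 4-{2-[(4S,4aR,7S,8aS)-4,7-bis[(tert-butyldimethylsilyl)oxy]-2-{[(tert-butyldimethylsilyl)oxy]methyl}-5,5,8a-trimethyl-3,4,4a,5,6,7,8,8a-octahydronaphthalen-1-yl]ethyl}furan-2(5H)-one | CC1(C)C[C@H](O[Si](C)(C)C(C)(C)C)C[C@]2(C)C(CCC3=CC(=O)OC3)=C(CO[Si](C)(C)C(C)(C)C)C[C@H](O[Si](C)(C)C(C)(C)C)[C@H]12 | intermediate
28 | 4-{2-[(4S,4aR,7S,8aS)-4,7-dihydroxy-2-(hydroxymethyl)-5,5,8a-trimethyl-3,4,4a,5,6,7,8,8a-octahydronaphthalen-1-yl]ethyl}furan-2(5H)-one (labdane locants: 2S,5R,6S,10S) | CC1(C)C[C@H](O)C[C@]2(C)C(CCC3=CC(=O)OC3)=C(CO)C[C@H](O)[C@H]12 | target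

## Step count and least certain steps

Total: 16 steps. Longest linear sequence: 14 steps (steps 1–5 and 8–16, from 1 to 28); the two-step branch (steps 6 and 7) joins at step 8.

**Step 10 (key step).** The most likely failure is premature capture of the alkenylpalladium by formate (reduction of the C9–O bond without ring closure), because insertion into the trisubstituted, β,β-disubstituted enone is slow. Fallback: from 18, Miyaura borylation (B2pin2, PdCl2(dppf), KOAc, dioxane) should give the alkenyl pinacolboronate F1 with boron cis to C7. A rhodium-catalysed intramolecular conjugate addition ([Rh(cod)OH]2, aqueous dioxane, 60 °C) then forms C9–C10 by transmetalation and 1,4-insertion with no hydride source present, and protonation of the rhodium enolate returns the route at 19.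

**Step 2.** What may go wrong is loss of stereocontrol through reversibility: retro-aldol equilibration and base-induced enolisation of 3 by the hindered, slowly reacting enolate would erode both the anti relation and the facial selectivity at C6. Fallback: from 2, the enolate is trapped (LiN(i-Pr)2, then Me3SiCl) as the silyl dienol ether F2. A Mukaiyama aldol addition to 3 under BF3·OEt2 (CH2Cl2, −78 °C) is non-basic and irreversible, should again follow non-chelation attack on the aldehyde, and returns at 4 after work-up; minor isomers would be removed by chromatography.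

**Step 4.** What may go wrong is enolisation of the hindered carbonyl instead of addition, followed by β-elimination of the silyloxy group. Fallback: from 5, methylenation of the vinylogous ester carbonyl with Cp2Ti(μ-CH2)(μ-Cl)AlMe2 (THF, pyridine, −40 → 0 °C) should give the exocyclic methylene dienol ether F3. Cold dilute acid then protonates the methylene terminus and hydrolyses the enol ether, which returns at 7 without any basic carbon nucleophile.

**Step 8.** What may go wrong is O-alkylation of the ambident enolate by the hard triflate, or decomposition of the β-silyloxy triflate (silyl participation, elimination) before it is captured. Fallback: from 8, taken from the periodate stage of step 5 without the borohydride stage, Knoevenagel condensation with 15 (TiCl4, pyridine, THF, 0 °C) should give the alkylidene keto ester F4. Conjugate reduction with Hantzsch ester (benzene, 60 °C) returns at 17; the C7–C8 bond is then made by carbonyl condensation and not by substitution.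

**Step 9.** What may go wrong is incomplete geometric control in the O-sulfonylation; the Z isomer cannot cyclise. Fallback: from 17, sulfonylation with TsCl, N-methylimidazole and Et3N (CH2Cl2, 0 °C), which proceeds through an N-sulfonylimidazolium ion and a non-chelated ammonium enolate, should give the E enol tosylate F5. The reductive Heck closure of this activated tosylate (Pd(OAc)2, XPhos, HCO2Na, DMF, 80 °C) returns at 19.

**Step 11.** What may go wrong is poor or reversed facial selectivity at C2 if ring A reacts through the other chair, in which the axial C20 and 4β-methyl groups screen the convex face. Fallback: from 19, reduction with NaBH4 (MeOH, 0 °C) to whatever alcohol the substrate prefers; if this is the 2-epimer F6, Mitsunobu inversion (4-nitrobenzoic acid, PPh3, DIAD, toluene) should give the inverted ester F7. Methanolysis (K2CO3, MeOH) returns at 20, which is then reduced with i-Bu2AlH as in step 11.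

## Further compounds

F1 | step 10 | methyl (2Z)-2-{(2S)-2-[(tert-butyldimethylsilyl)oxy]-2-[(1R)-2,6,6-trimethyl-4-oxocyclohex-2-en-1-yl]ethyl}-5-[(4-methoxyphenyl)methoxy]-3-(4,4,5,5-tetramethyl-1,3,2-dioxaborolan-2-yl)pent-2-enoate | CC1=CC(=O)CC(C)(C)[C@H]1[C@@H](O[Si](C)(C)C(C)(C)C)C/C(C(=O)OC)=C(\B1OC(C)(C)C(C)(C)O1)CCOCc1ccc(OC)cc1
F2 | step 2 | 1-ethoxy-5,5-dimethyl-3-[(trimethylsilyl)oxy]cyclohexa-1,3-diene | CCOC1=CC(O[Si](C)(C)C)=CC(C)(C)C1
F3 | step 4 | tert-butyl{(R)-[(4S)-2,2-dimethyl-1,3-dioxolan-4-yl][(1R)-4-ethoxy-6,6-dimethyl-2-methylidenecyclohex-3-en-1-yl]methoxy}dimethylsilane | C=C1C=C(OCC)CC(C)(C)[C@H]1[C@@H](O[Si](C)(C)C(C)(C)C)[C@@H]2COC(C)(C)O2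
F4 | step 8 | methyl 2-{(2S)-2-[(tert-butyldimethylsilyl)oxy]-2-[(1R)-2,6,6-trimethyl-4-oxocyclohex-2-en-1-yl]ethylidene}-5-[(4-methoxyphenyl)methoxy]-3-oxopentanoate (E/Z mixture) | CC1=CC(=O)CC(C)(C)[C@H]1[C@@H](O[Si](C)(C)C(C)(C)C)C=C(C(=O)OC)C(=O)CCOCc1ccc(OC)cc1
F5 | step 9 | methyl (2E)-2-{(2S)-2-[(tert-butyldimethylsilyl)oxy]-2-[(1R)-2,6,6-trimethyl-4-oxocyclohex-2-en-1-yl]ethyl}-5-[(4-methoxyphenyl)methoxy]-3-[(4-methylbenzenesulfonyl)oxy]pent-2-enoate | CC1=CC(=O)CC(C)(C)[C@H]1[C@@H](O[Si](C)(C)C(C)(C)C)C/C(C(=O)OC)=C(\OS(=O)(=O)c1ccc(C)cc1)CCOCc1ccc(OC)cc1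
F6 | step 11 | methyl (4S,4aR,7R,8aS)-4-[(tert-butyldimethylsilyl)oxy]-7-hydroxy-1-{2-[(4-methoxyphenyl)methoxy]ethyl}-5,5,8a-trimethyl-3,4,4a,5,6,7,8,8a-octahydronaphthalene-2-carboxylate | CC1(C)C[C@@H](O)C[C@]2(C)C(CCOCc3ccc(OC)cc3)=C(C(=O)OC)C[C@H](O[Si](C)(C)C(C)(C)C)[C@H]12
F7 | step 11 | methyl (4S,4aR,7S,8aS)-4-[(tert-butyldimethylsilyl)oxy]-1-{2-[(4-methoxyphenyl)methoxy]ethyl}-5,5,8a-trimethyl-7-[(4-nitrobenzoyl)oxy]-3,4,4a,5,6,7,8,8a-octahydronaphthalene-2-carboxylate | CC1(C)C[C@H](OC(=O)c3ccc(cc3)[N+](=O)[O-])C[C@]2(C)C(CCOCc3ccc(OC)cc3)=C(C(=O)OC)C[C@H](O[Si](C)(C)C(C)(C)C)[C@H]12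
A1 | alternative 1 | cis-fused methyl 2-[(tert-butyldimethylsilyl)oxy]-4,4,10-trimethyl-6,9-dioxo-bicyclic 8-carboxylate (labdane locants; product of the oxidative closure) | CC1(C)C[C@H](O[Si](C)(C)C(C)(C)C)C[C@]2(C)C(=O)C(C(=O)OC)CC(=O)[C@H]12
A2 | alternative 1 | ring A substrate with a β-keto ester arm on C10 and a cis trimethylsilyl enol ether arm on C5 | CC1(C)C[C@H](O[Si](C)(C)C(C)(C)C)C[C@](C)(C(=O)CC(=O)OC)[C@@H]1C(=C)O[Si](C)(C)C
A3 | alternative 2 | cis-fused methyl 2,6-bis[(tert-butyldimethylsilyl)oxy]-12-[(4-methoxyphenyl)methoxy] bicyclic 8-en-17-oate (labdane locants; cycloadduct) | CC1(C)C[C@H](O[Si](C)(C)C(C)(C)C)C[C@]2(C)C(CCOCc3ccc(OC)cc3)=C(C(=O)OC)C[C@H](O[Si](C)(C)C(C)(C)C)[C@H]12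
A4 | alternative 2 | open-chain 2-methoxycarbonyl diene with a tethered Z silyl enol ether (tether inside the diene) | C=C(C(=O)OC)/C(CCOCc1ccc(OC)cc1)=C(C)\C[C@@H](O[Si](C)(C)C(C)(C)C)CC(C)(C)/C=C\O[Si](C)(C)C(C)(C)C
A5 | alternative 3 | cis-fused methyl 12-[(tert-butyldimethylsilyl)oxy]-2,6-dioxo bicyclic 8-en-17-oate (labdane locants; Michael product) | CC1(C)CC(=O)C[C@]2(C)C(CCO[Si](C)(C)C(C)(C)C)=C(C(=O)OC)CC(=O)[C@H]12
A6 | alternative 3 | ring B substrate with an isopropylidene group on C5 and an acetonyl arm on C10 | CC(=O)C[C@]1(C)C(CCO[Si](C)(C)C(C)(C)C)=C(C(=O)OC)CC(=O)C1=C(C)C
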